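**Retrosynthetic overview**
1. Target (2S)-flavanone ⇒ break the C2–O1 bond of ring C to give the fully unprotected (E)-chalcone. Forward, a catalytic regio- and enantioselective 6-endo oxa-Michael closure makes ring C last and sets C2.
2. Chalcone ⇒ break Cα=Cβ to give 3'-(2,3-dihydroxybenzyl)-2',4',6'-trihydroxyacetophenone and benzaldehyde (protecting-group-free Claisen–Schmidt through the lithium polyanion).
3. Benzylated acetophenone ⇒ break ArCH2–Ar to give 2',4',6'-trihydroxyacetophenone and 2,3-dihydroxybenzyl alcohol (ortho-quinone methide Friedel–Crafts; positions 3' and 5' are equivalent, so only one mono-benzyl isomer can form).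
4. Ring order: ring A, ring B and the catechol ring are bought intact; ring C (the pyranone) is the only ring built, in the final step, and no protecting groups are used.

Assumption: 2,3-dihydroxybenzyl alcohol is taken as a purchasable catalogue compound, and 2',4',6'-trihydroxyacetophenone is used after drying its commercial monohydrate.

**Route**

Step 1
Reactants: 1 2',4',6'-trihydroxyacetophenone; 2 2,3-dihydroxybenzyl alcohol
Product: 4 1-[3-(2,3-dihydroxybenzyl)-2,4,6-trihydroxyphenyl]ethan-1-one, via ortho-quinone methide 3 (not isolated)
Conditions: 1 (3 equiv), BF3·OEt2 (0.3 equiv), 1,4-dioxane, 2 (1 equiv) added over 4 h, 20 °C, Ar; excess 1 recovered on silica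
Reagents that add atoms: none
Why: Acid-promoted loss of water from 2 gives the ortho-quinone methide (ortho-hydroxybenzyl cation) 3, which the much more nucleophilic phloroglucinol ring of 1 captures at C-3' in a Friedel–Crafts alkylation (3' and 5' are equivalent, so one regioisomer), with excess 1 and slow addition holding back double benzylation; no stereocentre is formed.

Step 2
Reactants: 4 1-[3-(2,3-dihydroxybenzyl)-2,4,6-trihydroxyphenyl]ethan-1-one; 5 benzaldehyde
Product: 7 (2E)-1-[3-(2,3-dihydroxybenzyl)-2,4,6-trihydroxyphenyl]-3-phenylprop-2-en-1-one, via aldol adduct 6 (not isolated)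
Conditions: LiN(SiMe3)2 (6.5 equiv, 1 M in THF), THF, −78 °C, 1 h; 5 (1.3 equiv), −78 → 20 °C, 16 h; 1 M HCl to pH 4 at 0 °C; Ar throughout; chromatographed and used at once
Reagents that add atoms: none
Why: Claisen–Schmidt condensation on the lithium pentaphenoxide-enolate (the five O–H are removed first, the sixth equivalent of base forms the methyl ketone enolate), with aldol addition to non-enolisable benzaldehyde and E1cB dehydration of 6 giving the conjugated (E)-enone as the thermodynamic alkene; the polyanion does not ring-close in aprotic base and the cold acidic quench keeps the chalcone open.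

Step 3
Reactants: 7 (2E)-1-[3-(2,3-dihydroxybenzyl)-2,4,6-trihydroxyphenyl]-3-phenylprop-2-en-1-one
Product: 8 (2S)-6-(2,3-dihydroxybenzyl)-5,7-dihydroxy-2-phenyl-2,3-dihydro-4H-chromen-4-one
Conditions: quinine- or quinidine-derived 9-epi-squaramide 3-{[3,5-bis(trifluoromethyl)phenyl]amino}-4-{[(6-methoxyquinolin-4-yl)(5-ethenyl-1-azabicyclo[2.2.2]octan-2-yl)methyl]amino}cyclobut-3-ene-1,2-dione (C32H28F6N4O3, 10 mol %, of the sense that gives the (2S)-flavanone), 2-MeTHF/toluene 1:3 (0.05 M), 4 Å molecular sieves, Ar, −10 °C, 48 h; then silica plug (EtOAc, 0.5 % AcOH) and recrystallisation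
Reagents that add atoms: none
Why: Proposed new method: a regio- and enantioselective 6-endo-trig oxa-Michael ring closure of a non-activated, fully unprotected 2',6'-dihydroxychalcone under bifunctional Brønsted-base/hydrogen-bond catalysis, a small-molecule mimic of chalcone isomerase. The quinuclidine nitrogen takes a proton from the acidic phloroglucinol unit (4'-OH, pKa about 7–8) to form a tight ammonium phenoxide ion pair, while the squaramide N–H pair binds the ketone oxygen, raising enone electrophilicity and stabilising the developing enolate, which the ammonium then protonates. The ketone stays chelated to the buttressed 2'-OH next to the benzyl group, so the unhindered 6'-oxygen lies syn to C-β and closes the C2–O1 bond, giving the 6-benzyl and not the 8-benzyl isomer (the same bias seen in uncatalysed closure of 3'-alkylated 2',4',6'-trihydroxychalcones, here reinforced by the bulk of the ion-paired catalyst). The working model has the appropriate pseudoenantiomer's quinoline/aryl wall covering the Re face, so attack occurs on the Si face of C-β and gives 2S. The product is kinetically safe because ring re-opening needs amine-mediated enolisation at C-3, which is slow at −10 °C in an aprotic medium. The closest known reactions are the cinchona thiourea-catalysed oxa-Michael cyclisation of α-carboxylate-activated 2'-hydroxychalcones and the enzymatic chalcone isomerase step, neither shown on a free polyphenolic 3'-substituted chalcone with two competing ortho hydroxyls.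

**Compound list**
1 | 1-(2,4,6-trihydroxyphenyl)ethan-1-one (2',4',6'-trihydroxyacetophenone) | CC(=O)c1c(O)cc(O)cc1O | starting material
2 | 3-(hydroxymethyl)benzene-1,2-diol (2,3-dihydroxybenzyl alcohol) | OCc1cccc(O)c1O | starting material
3 | 2-hydroxy-6-methylidenecyclohexa-2,4-dien-1-one (ortho-quinone methide) | C=C1C=CC=C(O)C1=O | intermediate
4 | 1-[3-(2,3-dihydroxybenzyl)-2,4,6-trihydroxyphenyl]ethan-1-one | CC(=O)c1c(O)cc(O)c(Cc2cccc(O)c2O)c1O | intermediate
5 | benzaldehyde | O=Cc1ccccc1 | starting material
6 | 1-[3-(2,3-dihydroxybenzyl)-2,4,6-trihydroxyphenyl]-3-hydroxy-3-phenylpropan-1-one (racemic aldol adduct; present in the flask as its lithium salt, neutral form drawn) | OC(CC(=O)c1c(O)cc(O)c(Cc2cccc(O)c2O)c1O)c1ccccc1 | intermediate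
7 | (2E)-1-[3-(2,3-dihydroxybenzyl)-2,4,6-trihydroxyphenyl]-3-phenylprop-2-en-1-one | O=C(/C=C/c1ccccc1)c1c(O)cc(O)c(Cc2cccc(O)c2O)c1O | intermediate
8 | (2S)-6-(2,3-dihydroxybenzyl)-5,7-dihydroxy-2-phenyl-2,3-dihydro-4H-chromen-4-one | O=C1C[C@@H](c2ccccc2)Oc2cc(O)c(Cc3cccc(O)c3O)c(O)c21 | target

**Totals**
Total step count: 3. Longest linear sequence: 3 steps (1 → 4 → 7 → 8).

**Steps most likely to fail, with fallbacks**

Step 3 (the proposed method) is the most uncertain. The electron-rich enone may turn over slowly, the enantioselectivity or the 6'-OH over 2'-OH preference may be only moderate, and the absolute sense of induction is to be established on the first run. The fallback, by known chemistry, sets out from 7. NaOAc in EtOH at reflux closes ring C without stereocontrol to give racemic 6-(2,3-dihydroxybenzyl)-5,7-dihydroxy-2-phenylchroman-4-one F6, together with the minor racemic 8-(2,3-dihydroxybenzyl)-5,7-dihydroxy-2-phenylchroman-4-one F7. The two regioisomers are separated by reversed-phase chromatography. F6 is then resolved by preparative supercritical-fluid chromatography on amylose tris(3,5-dimethylphenylcarbamate), and the (2S) fraction is 8, where the fallback comes back to the route. The unwanted half of F6 is re-equilibrated with NaOAc (ring opening and re-closure) and resolved again.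

Step 2 may suffer from a poorly soluble polyanion, incomplete enolisation, a stalled aldol adduct, or partial racemic ring closure on work-up. The fallback sets out from 4 and uses a protect–condense–deprotect sequence. NaH and MOMCl in DMF at 0 → 20 °C give 1-[3-{[2,3-bis(methoxymethoxy)phenyl]methyl}-2,4,6-tris(methoxymethoxy)phenyl]ethan-1-one F3. KOH in EtOH with 5 at 20 °C gives, through the pentakis(methoxymethyl) aldol adduct F4 (not isolated), the pentakis(methoxymethyl) (E)-chalcone F5. HCl in MeOH at 20 °C removes all five acetals and the fallback comes back at 7.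

Step 1 may give double benzylation, self-condensation of the quinone methide, or low conversion, because the acetyl group lowers the nucleophilicity of ring A. The fallback sets out from 2 and reverses the order of the two C–C bond formations. Compound 2 is added slowly to commercial phloroglucinol (5 equiv; far more nucleophilic and removed by aqueous wash) with BF3·OEt2 in 1,4-dioxane, again through 3, to give 2-(2,3-dihydroxybenzyl)benzene-1,3,5-triol F1. A Hoesch acylation (MeCN, ZnCl2, HCl gas, Et2O, 0 °C) then gives 1-[3-(2,3-dihydroxybenzyl)-2,4,6-trihydroxyphenyl]ethan-1-iminium chloride F2 (not isolated). Positions 4 and 6 of F1 are equivalent and the catechol ring is too unreactive for this reaction, so one isomer forms. Hydrolysis in water at 100 °C brings the fallback back at 4.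

**Further compounds**
F1 | step 1 | 2-(2,3-dihydroxybenzyl)benzene-1,3,5-triol | Oc1cc(O)c(Cc2cccc(O)c2O)c(O)c1
F2 | step 1 | 1-[3-(2,3-dihydroxybenzyl)-2,4,6-trihydroxyphenyl]ethan-1-iminium chloride | CC(=[NH2+])c1c(O)cc(O)c(Cc2cccc(O)c2O)c1O.[Cl-]
F3 | step 2 | 1-[3-{[2,3-bis(methoxymethoxy)phenyl]methyl}-2,4,6-tris(methoxymethoxy)phenyl]ethan-1-one | CC(=O)c1c(OCOC)cc(OCOC)c(Cc2cccc(OCOC)c2OCOC)c1OCOC
F4 | step 2 | 1-[3-{[2,3-bis(methoxymethoxy)phenyl]methyl}-2,4,6-tris(methoxymethoxy)phenyl]-3-hydroxy-3-phenylpropan-1-one (racemic) | OC(CC(=O)c1c(OCOC)cc(OCOC)c(Cc2cccc(OCOC)c2OCOC)c1OCOC)c1ccccc1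
F5 | step 2 | (2E)-1-[3-{[2,3-bis(methoxymethoxy)phenyl]methyl}-2,4,6-tris(methoxymethoxy)phenyl]-3-phenylprop-2-en-1-one | O=C(/C=C/c1ccccc1)c1c(OCOC)cc(OCOC)c(Cc2cccc(OCOC)c2OCOC)c1OCOC
F6 | step 3 | 6-(2,3-dihydroxybenzyl)-5,7-dihydroxy-2-phenylchroman-4-one (racemic) | O=C1CC(c2ccccc2)Oc2cc(O)c(Cc3cccc(O)c3O)c(O)c21
F7 | step 3 | 8-(2,3-dihydroxybenzyl)-5,7-dihydroxy-2-phenylchroman-4-one (racemic) | O=C1CC(c2ccccc2)Oc2c(Cc3cccc(O)c3O)c(O)cc(O)c21
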